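**Plan**

- Numbering: C1 is the CH carrying the pendant aryl (through C1′), C2 and C3 are the CH carbons carrying the hydroxymethyl carbons C2a and C3a, C4 is the ring CH2, C4a and C8a are the fusion carbons beside C4 and C1, ring A is the fused arene and ring B the carbocycle.
- Enabling feature: the pendant aryl has a free OH para to C1, so C1 can be the exocyclic carbon of a p-quinone methide; C2 is α to C2a, so with C2a as an aldehyde C2 becomes the nucleophilic carbon of an enamine.
- Retrosynthesis: cut C1–C2 (ring B) first, then C1–C8a (aryllithium plus silylated vanillin), then C3–C4 (benzylic alkylation of a pent-4-enoyl imide); the C7 and C3a oxygens travel as benzyl ethers.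
- Forward order: C3–C4 joins the chain to ring A, C1–C8a brings in the pendant ring, the terminal alkene is cut to the C2a aldehyde, and ring B closes last through C1–C2; both arenes are bought (6-bromovanillin, vanillin).
- Stereochemistry: C3 comes from an (R)-4-benzyloxazolidin-2-one-directed alkylation; C1 and C2 are set together in the ring closure by an (R)-diphenylprolinol silyl ether catalyst acting in concert with C3 (all-equatorial chair).

Key step: step 12

Remark: the carbinol carbon made in step 9 forms as both epimers and is carried unresolved through 16–19 (left undefined in their SMILES), because it becomes planar in the quinone methide.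

**Route**

Step 1
Reactants: 1 6-bromovanillin (2-bromo-4-hydroxy-5-methoxybenzaldehyde)
Product: 2 4-(benzyloxy)-2-bromo-5-methoxybenzaldehyde
Conditions: BnBr, K2CO3, DMF, rt
Reagents that add atoms: benzyl bromide, BrCc1ccccc1
Why: Williamson etherification of the phenoxide; benzyl is chosen so that it leaves together with the C3a benzyl ether in the final hydrogenolysis.

Step 2
Reactants: 2 4-(benzyloxy)-2-bromo-5-methoxybenzaldehyde
Product: 3 [4-(benzyloxy)-2-bromo-5-methoxyphenyl]methanol
Conditions: NaBH4, MeOH/THF, 0 °C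
Reagents that add atoms: none
Why: Borohydride reduction of the aryl aldehyde to the benzylic alcohol, which leaves the aryl bromide and the benzyl ether untouched.

Step 3
Reactants: 3 [4-(benzyloxy)-2-bromo-5-methoxyphenyl]methanol
Product: 4 1-(benzyloxy)-5-bromo-4-(bromomethyl)-2-methoxybenzene
Conditions: PBr3, CH2Cl2, 0 °C
Reagents that add atoms: phosphorus tribromide, BrP(Br)Br
Why: Bromination of the electron-rich benzylic alcohol with PBr3 (SN2 displacement of the phosphite ester) gives the alkylating agent for the C3–C4 bond.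

Step 4
Reactants: 5 pent-4-enoic acid; 6 (R)-4-benzyloxazolidin-2-one
Product: 8 (R)-4-benzyl-3-(pent-4-enoyl)oxazolidin-2-one, via pent-4-enoic pivalic anhydride 7 (not isolated)
Conditions: t-BuCOCl, Et3N, THF, −20 °C; then LiCl, 6, −20 °C to rt
Reagents that add atoms: none
Why: Mixed-anhydride N-acylation of the oxazolidinone (LiCl/Et3N), in which the nitrogen attacks the unhindered pentenoyl carbonyl of 7; the auxiliary stereocentre is not touched.

Step 5
Reactants: 8 (R)-4-benzyl-3-(pent-4-enoyl)oxazolidin-2-one; 4 1-(benzyloxy)-5-bromo-4-(bromomethyl)-2-methoxybenzene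
Product: 10 (4R)-4-benzyl-3-[(2S)-2-[[4-(benzyloxy)-2-bromo-5-methoxyphenyl]methyl]pent-4-enoyl]oxazolidin-2-one, via sodium enolate 9 (not isolated)
Conditions: NaN(SiMe3)2, THF, −78 °C; then 4, −78 to −20 °C
Reagents that add atoms: none
Why: Oxazolidinone-auxiliary (Evans-type) alkylation, in which the chelated (Z)-enolate 9 is attacked by the benzylic bromide on the face opposite the auxiliary benzyl group; with the (R)-auxiliary this gives the (2S) centre that becomes C3 (R in the target).

Step 6
Reactants: 10 (4R)-4-benzyl-3-[(2S)-2-[[4-(benzyloxy)-2-bromo-5-methoxyphenyl]methyl]pent-4-enoyl]oxazolidin-2-one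
Product: 11 (2S)-2-[[4-(benzyloxy)-2-bromo-5-methoxyphenyl]methyl]pent-4-en-1-ol
Conditions: LiBH4, MeOH (1 equiv), THF, 0 °C
Reagents that add atoms: none
Why: Reductive cleavage of the N-acyloxazolidinone at the exocyclic carbonyl gives the primary alcohol (C3a) without touching the adjacent stereocentre, the aryl bromide or the alkene.

Step 7
Reactants: 11 (2S)-2-[[4-(benzyloxy)-2-bromo-5-methoxyphenyl]methyl]pent-4-en-1-ol
Product: 12 1-(benzyloxy)-4-[(2S)-2-[(benzyloxy)methyl]pent-4-en-1-yl]-5-bromo-2-methoxybenzene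
Conditions: NaH, BnBr, Bu4NI (cat.), THF/DMF, 0 °C to rt
Reagents that add atoms: benzyl bromide, BrCc1ccccc1
Why: Williamson benzylation of the primary alkoxide; the ether keeps the C3a oxygen from quenching the aryllithium and from forming a five-membered lactol with the later aldehyde.

Step 8
Reactants: 13 vanillin
Product: 14 4-[(tert-butyldimethylsilyl)oxy]-3-methoxybenzaldehyde
Conditions: t-BuMe2SiCl, imidazole, DMF, rt
Reagents that add atoms: tert-butyldimethylsilyl chloride, CC(C)(C)[Si](C)(C)Cl
Why: Imidazole-promoted silylation of the phenol masks the acidic OH for the organolithium addition and shields the guaiacol unit from periodate in step 10.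

Step 9
Reactants: 12 1-(benzyloxy)-4-[(2S)-2-[(benzyloxy)methyl]pent-4-en-1-yl]-5-bromo-2-methoxybenzene; 14 4-[(tert-butyldimethylsilyl)oxy]-3-methoxybenzaldehyde
Product: 16 [5-(benzyloxy)-2-[(2S)-2-[(benzyloxy)methyl]pent-4-en-1-yl]-4-methoxyphenyl][4-[(tert-butyldimethylsilyl)oxy]-3-methoxyphenyl]methanol (both carbinol epimers), via aryllithium 15 (not isolated)
Conditions: n-BuLi, THF, −78 °C; then 14, −78 °C; aq. NH4Cl
Reagents that add atoms: none
Why: Bromine–lithium exchange outpaces deprotonation at −78 °C and the aryllithium 15 adds 1,2 to the aldehyde to form C1–C8a; the new carbinol centre forms without control and needs none.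

Step 10
Reactants: 16 [5-(benzyloxy)-2-[(2S)-2-[(benzyloxy)methyl]pent-4-en-1-yl]-4-methoxyphenyl][4-[(tert-butyldimethylsilyl)oxy]-3-methoxyphenyl]methanol
Product: 18 (3R)-4-[4-(benzyloxy)-2-[[4-[(tert-butyldimethylsilyl)oxy]-3-methoxyphenyl](hydroxy)methyl]-5-methoxyphenyl]-3-[(benzyloxy)methyl]butanal, via vicinal diol 17 (not isolated)
Conditions: OsO4 (2 mol %), NaIO4, 2,6-lutidine, 1,4-dioxane/H2O, rt
Reagents that add atoms: osmium tetraoxide, O=[Os](=O)(=O)=O; sodium periodate (terminal oxidant that restores it), [Na+].[O-]I(=O)(=O)=O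
Why: Lemieux–Johnson oxidation (osmium-catalysed dihydroxylation of the terminal alkene to diol 17, then periodate glycol cleavage, buffered by 2,6-lutidine) unveils the C2a aldehyde; the diaryl carbinol, silyl ether and benzyl ethers are not expected to be oxidised.

Step 11
Reactants: 18 (3R)-4-[4-(benzyloxy)-2-[[4-[(tert-butyldimethylsilyl)oxy]-3-methoxyphenyl](hydroxy)methyl]-5-methoxyphenyl]-3-[(benzyloxy)methyl]butanal
Product: 19 (3R)-4-[4-(benzyloxy)-2-[hydroxy(4-hydroxy-3-methoxyphenyl)methyl]-5-methoxyphenyl]-3-[(benzyloxy)methyl]butanal (both carbinol epimers)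
Conditions: Bu4NF, AcOH, THF, 0 °C
Reagents that add atoms: none
Why: Fluoride desilylation of the aryl silyl ether, buffered with acetic acid so that neither aldol condensation nor base-triggered quinone methide formation sets in, frees the phenol needed for the ring closure.

Step 12
Reactants: 19 (3R)-4-[4-(benzyloxy)-2-[hydroxy(4-hydroxy-3-methoxyphenyl)methyl]-5-methoxyphenyl]-3-[(benzyloxy)methyl]butanal
Product: 22 (1S,2R,3R)-7-(benzyloxy)-3-[(benzyloxy)methyl]-1-(4-hydroxy-3-methoxyphenyl)-6-methoxy-1,2,3,4-tetrahydronaphthalene-2-carbaldehyde, via quinone methide aldehyde 20 (not isolated), via quinone methide enamine 21 (not isolated)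
Conditions: (R)-2-[diphenyl(trimethylsilyloxy)methyl]pyrrolidine (20 mol %), (PhO)2P(O)OH (20 mol %), CHCl3 (0.05 M), 0 °C to rt
Reagents that add atoms: none
Why: Acid-promoted loss of water turns the 4-hydroxybenzhydrol into p-quinone methide 20 and the pyrrolidine condenses with the aldehyde to (E)-enamine 21, whose carbon C2 adds to the exocyclic carbon C1 (1,6-addition); the pendant ring re-aromatises to the phenol and hydrolysis of the iminium ion returns catalyst and aldehyde. The closest known reaction type is the aminocatalytic enantioselective α-alkylation of aldehydes by p-quinone methides, including those released in situ from 4-hydroxybenzylic alcohols by a Brønsted acid, run here intramolecularly. Ring B closes in a 6-exo-trig mode with respect to the C1=C1′ bond (6-enolexo for the enamine). C2 is set by the catalyst, whose diphenyl(silyloxy)methyl arm covers one enamine face so that C1 bonds to the other; the (R)-antipode is the one whose open face coincides with the chair-like transition state that keeps the C3 benzyloxymethyl group equatorial, and C2 stays epimerisable through the enamine towards this all-equatorial aldehyde, while C1 is set in the same chair with the quinone methide ring pseudo-equatorial and hence trans to the C2 formyl carbon. The step needs C-alkylation at C1 by C2 alone, which the substrate secures: C1 has only aryl neighbours, so the quinone methide cannot tautomerise to a styrene, C1 is already bonded to ring A, so no Friedel–Crafts closure competes, the C3a benzyl ether rules out lactol formation, and high dilution disfavours capture by a second phenol.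

Step 13
Reactants: 22 (1S,2R,3R)-7-(benzyloxy)-3-[(benzyloxy)methyl]-1-(4-hydroxy-3-methoxyphenyl)-6-methoxy-1,2,3,4-tetrahydronaphthalene-2-carbaldehyde
Product: 23 [(1S,2R,3R)-7-(benzyloxy)-3-[(benzyloxy)methyl]-1-(4-hydroxy-3-methoxyphenyl)-6-methoxy-1,2,3,4-tetrahydronaphthalen-2-yl]methanol
Conditions: NaBH4, MeOH, 0 °C
Reagents that add atoms: none
Why: Borohydride reduction of the aldehyde to the C2a primary alcohol at 0 °C should be faster than any epimerisation at C2, and nothing else in 22 is reducible.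

Step 14
Reactants: 23 [(1S,2R,3R)-7-(benzyloxy)-3-[(benzyloxy)methyl]-1-(4-hydroxy-3-methoxyphenyl)-6-methoxy-1,2,3,4-tetrahydronaphthalen-2-yl]methanol
Product: 24 (+)-isolariciresinol
Conditions: H2 (1 atm), Pd/C (10 wt % Pd on carbon), MeOH/EtOAc, rt
Reagents that add atoms: none
Why: Catalytic hydrogenolysis of the aryl and alkyl benzyl ethers frees the C7 phenol and the C3a alcohol; the C–C bonds at the doubly benzylic C1 and the three stereocentres are not affected.

**Compound list**

1 | 6-bromovanillin (2-bromo-4-hydroxy-5-methoxybenzaldehyde) | O=Cc1cc(OC)c(O)cc1Br | starting material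
2 | 4-(benzyloxy)-2-bromo-5-methoxybenzaldehyde | O=Cc1cc(OC)c(OCc2ccccc2)cc1Br | intermediate
3 | [4-(benzyloxy)-2-bromo-5-methoxyphenyl]methanol | OCc1cc(OC)c(OCc2ccccc2)cc1Br | intermediate
4 | 1-(benzyloxy)-5-bromo-4-(bromomethyl)-2-methoxybenzene | BrCc1cc(OC)c(OCc2ccccc2)cc1Br | intermediate
5 | pent-4-enoic acid | C=CCCC(=O)O | starting material
6 | (R)-4-benzyloxazolidin-2-one | O=C1N[C@H](Cc2ccccc2)CO1 | starting material
7 | pent-4-enoic pivalic anhydride (formed in situ) | C=CCCC(=O)OC(=O)C(C)(C)C | intermediate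
8 | (R)-4-benzyl-3-(pent-4-enoyl)oxazolidin-2-one | C=CCCC(=O)N1[C@H](Cc2ccccc2)COC1=O | intermediate
9 | sodium (Z)-enolate of 8 (formed in situ) | C=CC/C=C(\[O-])N1[C@H](Cc2ccccc2)COC1=O.[Na+] | intermediate
10 | (4R)-4-benzyl-3-[(2S)-2-[[4-(benzyloxy)-2-bromo-5-methoxyphenyl]methyl]pent-4-enoyl]oxazolidin-2-one | C=CC[C@@H](Cc1cc(OC)c(OCc2ccccc2)cc1Br)C(=O)N1[C@H](Cc2ccccc2)COC1=O | intermediate
11 | (2S)-2-[[4-(benzyloxy)-2-bromo-5-methoxyphenyl]methyl]pent-4-en-1-ol | C=CC[C@@H](Cc1cc(OC)c(OCc2ccccc2)cc1Br)CO | intermediate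
12 | 1-(benzyloxy)-4-[(2S)-2-[(benzyloxy)methyl]pent-4-en-1-yl]-5-bromo-2-methoxybenzene | C=CC[C@@H](Cc1cc(OC)c(OCc2ccccc2)cc1Br)COCc1ccccc1 | intermediate
13 | vanillin | COc1cc(C=O)ccc1O | starting material
14 | 4-[(tert-butyldimethylsilyl)oxy]-3-methoxybenzaldehyde | COc1cc(C=O)ccc1O[Si](C)(C)C(C)(C)C | intermediate
15 | aryllithium from 12 by bromine–lithium exchange (formed in situ) | C=CC[C@@H](Cc1cc(OC)c(OCc2ccccc2)cc1[Li])COCc1ccccc1 | intermediate
16 | [5-(benzyloxy)-2-[(2S)-2-[(benzyloxy)methyl]pent-4-en-1-yl]-4-methoxyphenyl][4-[(tert-butyldimethylsilyl)oxy]-3-methoxyphenyl]methanol (both carbinol epimers) | C=CC[C@@H](Cc1cc(OC)c(OCc2ccccc2)cc1C(O)c1ccc(O[Si](C)(C)C(C)(C)C)c(OC)c1)COCc1ccccc1 | intermediate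
17 | vicinal diol from dihydroxylation of the terminal alkene of 16 (diastereomer mixture, formed in situ) | OCC(O)C[C@@H](Cc1cc(OC)c(OCc2ccccc2)cc1C(O)c1ccc(O[Si](C)(C)C(C)(C)C)c(OC)c1)COCc1ccccc1 | intermediate
18 | (3R)-4-[4-(benzyloxy)-2-[[4-[(tert-butyldimethylsilyl)oxy]-3-methoxyphenyl](hydroxy)methyl]-5-methoxyphenyl]-3-[(benzyloxy)methyl]butanal (both carbinol epimers) | O=CC[C@@H](Cc1cc(OC)c(OCc2ccccc2)cc1C(O)c1ccc(O[Si](C)(C)C(C)(C)C)c(OC)c1)COCc1ccccc1 | intermediate
19 | (3R)-4-[4-(benzyloxy)-2-[hydroxy(4-hydroxy-3-methoxyphenyl)methyl]-5-methoxyphenyl]-3-[(benzyloxy)methyl]butanal (both carbinol epimers) | O=CC[C@@H](Cc1cc(OC)c(OCc2ccccc2)cc1C(O)c1ccc(O)c(OC)c1)COCc1ccccc1 | intermediate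
20 | (3R)-4-[4-(benzyloxy)-5-methoxy-2-[(3-methoxy-4-oxocyclohexa-2,5-dien-1-ylidene)methyl]phenyl]-3-[(benzyloxy)methyl]butanal (p-quinone methide, formed in situ) | O=CC[C@@H](Cc1cc(OC)c(OCc2ccccc2)cc1C=C1C=CC(=O)C(OC)=C1)COCc1ccccc1 | intermediate
21 | (E)-enamine of 20 with (R)-2-[diphenyl(trimethylsilyloxy)methyl]pyrrolidine (formed in situ) | C[Si](C)(C)OC(c1ccccc1)(c1ccccc1)[C@H]1CCCN1/C=C/[C@@H](Cc1cc(OC)c(OCc2ccccc2)cc1C=C1C=CC(=O)C(OC)=C1)COCc1ccccc1 | intermediate
22 | (1S,2R,3R)-7-(benzyloxy)-3-[(benzyloxy)methyl]-1-(4-hydroxy-3-methoxyphenyl)-6-methoxy-1,2,3,4-tetrahydronaphthalene-2-carbaldehyde | COc1cc([C@H]2c3cc(OCc4ccccc4)c(OC)cc3C[C@@H](COCc3ccccc3)[C@@H]2C=O)ccc1O | intermediate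
23 | [(1S,2R,3R)-7-(benzyloxy)-3-[(benzyloxy)methyl]-1-(4-hydroxy-3-methoxyphenyl)-6-methoxy-1,2,3,4-tetrahydronaphthalen-2-yl]methanol | COc1cc([C@H]2c3cc(OCc4ccccc4)c(OC)cc3C[C@@H](COCc3ccccc3)[C@@H]2CO)ccc1O | intermediate
24 | (+)-isolariciresinol, [(1S,2R,3R)-7-hydroxy-1-(4-hydroxy-3-methoxyphenyl)-3-(hydroxymethyl)-6-methoxy-1,2,3,4-tetrahydronaphthalen-2-yl]methanol | COc1cc([C@H]2c3cc(O)c(OC)cc3C[C@@H](CO)[C@@H]2CO)ccc1O | target

**Step count and risks**

Total step count: 14. Longest linear sequence: 12 steps (steps 1–3, 5–7 and 9–14, from 6-bromovanillin).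

Steps most likely to fail:

Step 12. The ring closure may show poor facial discrimination at C1, or the quinone methide may be captured by the phenol of a second molecule and oligomerise before the enamine reaches it. The fallback sets out from 18 and replaces aminocatalysis by a substrate-controlled Mukaiyama-type SN1 alkylation. t-BuMe2SiOTf and Et3N in CH2Cl2 would silylate the carbinol and convert the aldehyde into its silyl enol ether, giving 18 as its tert-butyldimethylsilyl enol ether bearing a tert-butyldimethylsilyl ether on the carbinol oxygen F1. BF3·OEt2 in CH2Cl2 at −78 °C would ionise the benzhydryl silyl ether to the cation stabilised by both arenes, which the enol ether should trap through the chair with C3 equatorial, with DBU equilibration at C2 if needed, to give (1S,2R,3R)-7-(benzyloxy)-3-[(benzyloxy)methyl]-1-[4-[(tert-butyldimethylsilyl)oxy]-3-methoxyphenyl]-6-methoxy-1,2,3,4-tetrahydronaphthalene-2-carbaldehyde F2. Bu4NF/AcOH then frees the phenol and the route is rejoined at 22.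

Step 10. The oxidative cleavage may lose chemoselectivity, through oxidation of the electron-rich diaryl carbinol or over-oxidation next to the new aldehyde. The fallback sets out from 12 and moves the cleavage ahead of the carbinol. OsO4/NaIO4/2,6-lutidine on 12 would give (3R)-4-[4-(benzyloxy)-2-bromo-5-methoxyphenyl]-3-[(benzyloxy)methyl]butanal F3, and NaBH4 would reduce it to (3R)-4-[4-(benzyloxy)-2-bromo-5-methoxyphenyl]-3-[(benzyloxy)methyl]butan-1-ol F4. Two equivalents of n-BuLi (alkoxide formation, then bromine–lithium exchange) followed by 14 would give (3R)-4-[4-(benzyloxy)-2-[[4-[(tert-butyldimethylsilyl)oxy]-3-methoxyphenyl](hydroxy)methyl]-5-methoxyphenyl]-3-[(benzyloxy)methyl]butan-1-ol F5. A primary-selective aerobic oxidation with a monovalent copper/nitroxyl system ([Cu(MeCN)4]OTf, 2,2′-bipyridine, TEMPO, N-methylimidazole, air, MeCN) should then oxidise only the primary alcohol, and the route is rejoined at 18.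

Step 9. Proton transfer to the aryllithium, or metalation of a benzylic ether position, may compete with a slow addition to the electron-rich aldehyde and return debrominated arene. The fallback sets out from 12 and reverses the polarity of the coupling. The aryllithium would be trapped with DMF, a fast small electrophile, to give 5-(benzyloxy)-2-[(2S)-2-[(benzyloxy)methyl]pent-4-en-1-yl]-4-methoxybenzaldehyde F6. Commercial 4-bromo-2-methoxyphenol would be silylated (t-BuMe2SiCl, imidazole) to (4-bromo-2-methoxyphenoxy)(tert-butyl)dimethylsilane F7 and converted with Mg in THF into [4-[(tert-butyldimethylsilyl)oxy]-3-methoxyphenyl]magnesium bromide F8. Addition of F8 to F6 at 0 °C rejoins the route at 16.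

**Further compounds**

F1 | step 12 | 18 as its tert-butyldimethylsilyl enol ether (E/Z mixture) bearing a tert-butyldimethylsilyl ether on the carbinol oxygen | CC(C)(C)[Si](C)(C)OC=C[C@@H](Cc1cc(OC)c(OCc2ccccc2)cc1C(O[Si](C)(C)C(C)(C)C)c1ccc(O[Si](C)(C)C(C)(C)C)c(OC)c1)COCc1ccccc1
F2 | step 12 | (1S,2R,3R)-7-(benzyloxy)-3-[(benzyloxy)methyl]-1-[4-[(tert-butyldimethylsilyl)oxy]-3-methoxyphenyl]-6-methoxy-1,2,3,4-tetrahydronaphthalene-2-carbaldehyde | COc1cc([C@H]2c3cc(OCc4ccccc4)c(OC)cc3C[C@@H](COCc3ccccc3)[C@@H]2C=O)ccc1O[Si](C)(C)C(C)(C)C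
F3 | step 10 | (3R)-4-[4-(benzyloxy)-2-bromo-5-methoxyphenyl]-3-[(benzyloxy)methyl]butanal | O=CC[C@@H](Cc1cc(OC)c(OCc2ccccc2)cc1Br)COCc1ccccc1
F4 | step 10 | (3R)-4-[4-(benzyloxy)-2-bromo-5-methoxyphenyl]-3-[(benzyloxy)methyl]butan-1-ol | OCC[C@@H](Cc1cc(OC)c(OCc2ccccc2)cc1Br)COCc1ccccc1
F5 | step 10 | (3R)-4-[4-(benzyloxy)-2-[[4-[(tert-butyldimethylsilyl)oxy]-3-methoxyphenyl](hydroxy)methyl]-5-methoxyphenyl]-3-[(benzyloxy)methyl]butan-1-ol (both carbinol epimers) | OCC[C@@H](Cc1cc(OC)c(OCc2ccccc2)cc1C(O)c1ccc(O[Si](C)(C)C(C)(C)C)c(OC)c1)COCc1ccccc1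
F6 | step 9 | 5-(benzyloxy)-2-[(2S)-2-[(benzyloxy)methyl]pent-4-en-1-yl]-4-methoxybenzaldehyde | C=CC[C@@H](Cc1cc(OC)c(OCc2ccccc2)cc1C=O)COCc1ccccc1
F7 | step 9 | (4-bromo-2-methoxyphenoxy)(tert-butyl)dimethylsilane | COc1cc(Br)ccc1O[Si](C)(C)C(C)(C)C
F8 | step 9 | [4-[(tert-butyldimethylsilyl)oxy]-3-methoxyphenyl]magnesium bromide | COc1cc([Mg]Br)ccc1O[Si](C)(C)C(C)(C)C
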